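**Retrosynthetic overview**
1. The last bond made is the ester C(=O)–O between the ring A acid, 2,4-bis(benzyloxy)-6-undecylbenzoic acid, and the (R)-carbinol; the four benzyl ethers are removed in one final hydrogenolysis.
2. The strategy rests on ring B: a benzene ring with oxygens at C1 and C3 and the seven-methylene tether to the carbinol at C5, which is the aromatised form of a 5-alkylcyclohexane-1,3-dione.
3. That dione ring is cut at C4–C5 and C2–C3 into dimethyl malonate and an (R)-12-silyloxy-pentadec-3-en-2-one (Michael–Claisen annulation); the malonate ester left on C4 is lost by decarboxylation.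
4. The enone comes from cross-metathesis of but-3-en-2-one with an (R)-4-silyloxy-tridec-12-ene, itself from (R)-2-propyloxirane and oct-7-enylmagnesium bromide; the only stereocentre is bought.
5. Ring A is bought as an arene (3,5-bis(benzyloxy)benzyl bromide) and elaborated by alkylation, formylation and oxidation; ring B is the only ring formed (step 4) and is aromatised in step 6.

Key step: step 4

Remark: the carbinol is carried as a triisopropylsilyl (TIPS) ether, since a secondary TIPS ether should withstand the methoxide, hot aqueous hydroxide and dilute acid of steps 4 and 5; compounds 9–11 are mixtures at the ring or chain carbons created in step 4 (no descriptors given, as these centres vanish later), and 16 and 17 are taken as purchasable.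

**Step 1**
Reactants: 1 8-bromooct-1-ene; 2 (R)-2-propyloxirane
Product: 4 (R)-tridec-12-en-4-ol, via oct-7-enylmagnesium bromide 3 (not isolated)
Conditions: Mg, THF, 40 °C; then CuI (10 mol%), 2, THF, −30 to 0 °C; 1 M HCl quench
Reagents that add atoms: none
Why: Copper-catalysed Grignard opening of a terminal epoxide occurs by SN2 attack at the unsubstituted CH2, so the stereocentre of (R)-2-propyloxirane is not touched and becomes the R carbinol.

**Step 2**
Reactants: 4 (R)-tridec-12-en-4-ol
Product: 5 (R)-triisopropyl(tridec-12-en-4-yloxy)silane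
Conditions: TIPSOTf, 2,6-lutidine, CH2Cl2, 0 °C to rt
Reagents that add atoms: triisopropylsilyl trifluoromethanesulfonate, CC(C)[Si](OS(=O)(=O)C(F)(F)F)(C(C)C)C(C)C
Why: Silylation of a secondary alcohol with a silyl triflate and a hindered pyridine base is standard and leaves the C–O stereocentre unchanged.

**Step 3**
Reactants: 5 (R)-triisopropyl(tridec-12-en-4-yloxy)silane; 6 but-3-en-2-one
Product: 7 (R,E)-12-(triisopropylsilyloxy)pentadec-3-en-2-one
Conditions: 6 (3 equiv), second-generation Grubbs catalyst RuCl2(=CHPh)(PCy3)(H2IMes) (5 mol%), CH2Cl2, 40 °C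
Reagents that add atoms: none
Why: Olefin cross-metathesis of a terminal alkene with an electron-poor enone partner should favour the cross product with E geometry, with loss of ethene, and the silyl ether is inert to the ruthenium carbene.

**Step 4**
Reactants: 7 (R,E)-12-(triisopropylsilyloxy)pentadec-3-en-2-one; 8 dimethyl malonate
Product: 10 methyl 6-[(R)-8-(triisopropylsilyloxy)undecyl]-2,4-dioxocyclohexane-1-carboxylate, via Michael adduct 9 (not isolated)
Conditions: 8 (1.2 equiv), NaOMe (1.2 equiv), MeOH, reflux; then cold 1 M HCl to pH 3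
Reagents that add atoms: none
Why: Methoxide generates sodio dimethyl malonate, a soft stabilised carbanion that adds 1,4 to enone 7 at C4 to give keto diester 9, whose ketone enolate on the methyl side (C1) then attacks one malonate ester carbonyl and expels methoxide. The closest known reaction is the classical malonate Michael–Claisen (Dieckmann-type) condensation of alk-3-en-2-ones to 4-carbalkoxy-5-alkylcyclohexane-1,3-diones, as in the dimedone synthesis. Ring B closes by a 6-exo-trig acylation of the enolate carbon on the ester C=O, and only the methyl-side enolate can do this, because the C3 enolate would have to form a four-membered ring. The two ring stereocentres created (C1 and C6 of the cyclohexane) are not controlled and need not be, since C1 is epimerisable and both are flattened in steps 5 and 6, while the remote (R)-carbinol, masked as its TIPS ether, takes no part. The step needs chemoselectivity for conjugate over carbonyl addition and for ring closure over retro-Michael or intermolecular condensation; the soft nucleophile, the favoured six-membered closure and the irreversible deprotonation of the acidic β-dicarbonyl product should secure it.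

**Step 5**
Reactants: 10 methyl 6-[(R)-8-(triisopropylsilyloxy)undecyl]-2,4-dioxocyclohexane-1-carboxylate
Product: 12 5-[(R)-8-(triisopropylsilyloxy)undecyl]cyclohexane-1,3-dione, via dioxo carboxylic acid 11 (not isolated)
Conditions: NaOH (2 M aq.), MeOH, 70 °C; then 2 M HCl to pH 3, 70 °C
Reagents that add atoms: none
Why: Saponification followed by acidification gives a β-keto acid that should decarboxylate through the usual cyclic transition state on gentle warming, the dione being shielded from retro-Claisen cleavage as its enolate in base and the secondary TIPS ether tolerating both media.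

**Step 6**
Reactants: 12 5-[(R)-8-(triisopropylsilyloxy)undecyl]cyclohexane-1,3-dione
Product: 13 5-[(R)-8-(triisopropylsilyloxy)undecyl]benzene-1,3-diol
Conditions: 10% Pd/C, triglyme, 215 °C, argon sweep
Reagents that add atoms: none
Why: Heterogeneous catalytic dehydrogenation over palladium should remove one equivalent of H2 from the enolised dione, driven by aromatisation to the resorcinol, under neutral conditions that leave the silyl ether alone.

**Step 7**
Reactants: 13 5-[(R)-8-(triisopropylsilyloxy)undecyl]benzene-1,3-diol
Product: 14 1,3-bis(benzyloxy)-5-[(R)-8-(triisopropylsilyloxy)undecyl]benzene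
Conditions: BnBr (2.5 equiv), K2CO3, DMF, 50 °C
Reagents that add atoms: benzyl bromide, BrCc1ccccc1
Why: Williamson ether synthesis, in which the phenoxides formed with K2CO3 are O-benzylated while the silyl ether is inert.

**Step 8**
Reactants: 14 1,3-bis(benzyloxy)-5-[(R)-8-(triisopropylsilyloxy)undecyl]benzene
Product: 15 (R)-11-[3,5-bis(benzyloxy)phenyl]undecan-4-ol
Conditions: TBAF, THF, 50 °C
Reagents that add atoms: none
Why: Fluoride-mediated desilylation cleaves the Si–O bond only, so the carbinol keeps its R configuration and the benzyl ethers stay in place.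

**Step 9**
Reactants: 16 3,5-bis(benzyloxy)benzyl bromide; 17 decylmagnesium bromide
Product: 18 1,3-bis(benzyloxy)-5-undecylbenzene
Conditions: 17 (1.3 equiv), Li2CuCl4 (3 mol%), THF, −10 °C to rt
Reagents that add atoms: none
Why: Copper-catalysed (Kochi-type) sp3–sp3 cross-coupling of an alkyl Grignard reagent with a benzylic bromide should install the undecyl chain, the aryl benzyl ethers being inert.

**Step 10**
Reactants: 18 1,3-bis(benzyloxy)-5-undecylbenzene
Product: 19 2,4-bis(benzyloxy)-6-undecylbenzaldehyde
Conditions: POCl3, DMF, 0 to 70 °C; then ice-water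
Reagents that add atoms: N,N-dimethylformamide, CN(C)C=O; water, O
Why: Vilsmeier–Haack formylation should take place at the ring position para to one benzyloxy group and ortho to the other, which is favoured over the crowded position between the two ethers, and hydrolysis of the iminium salt gives the aldehyde.

**Step 11**
Reactants: 19 2,4-bis(benzyloxy)-6-undecylbenzaldehyde
Product: 20 2,4-bis(benzyloxy)-6-undecylbenzoic acid
Conditions: NaClO2, NaH2PO4, 2-methylbut-2-ene, t-BuOH/THF/H2O, rt
Reagents that add atoms: sodium chlorite, [Na+].[O-]Cl=O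
Why: Pinnick oxidation converts the hindered aryl aldehyde to the acid under buffered conditions, with 2-methylbut-2-ene scavenging HOCl so that the electron-rich ring is not chlorinated.

**Step 12**
Reactants: 20 2,4-bis(benzyloxy)-6-undecylbenzoic acid; 15 (R)-11-[3,5-bis(benzyloxy)phenyl]undecan-4-ol
Product: 22 (R)-11-[3,5-bis(benzyloxy)phenyl]undecan-4-yl 2,4-bis(benzyloxy)-6-undecylbenzoate, via acid chloride 21 (not isolated)
Conditions: (COCl)2, DMF (cat.), CH2Cl2, 0 °C to rt, evaporate; then 15, Et3N, DMAP, CH2Cl2, rt to 40 °C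
Reagents that add atoms: none
Why: Acylation of the secondary alcohol by the acid chloride under DMAP nucleophilic catalysis forms the ester at the acyl carbon, as in the preparation of mesitoate esters from 2,6-disubstituted benzoyl chlorides, so the R configuration of the carbinol is retained.

**Step 13**
Reactants: 22 (R)-11-[3,5-bis(benzyloxy)phenyl]undecan-4-yl 2,4-bis(benzyloxy)-6-undecylbenzoate
Product: 23 (R)-11-(3,5-dihydroxyphenyl)undecan-4-yl 2,4-dihydroxy-6-undecylbenzoate (CNP0146287.1)
Conditions: H2 (1 atm), 10% Pd/C, EtOAc/MeOH, rt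
Reagents that add atoms: none
Why: Catalytic hydrogenolysis should cleave the four aryl benzyl ethers to phenols and toluene, while the non-benzylic secondary alkyl benzoate and its stereocentre are not affected.

**Compound list**
1 | 8-bromooct-1-ene | C=CCCCCCCBr | starting material
2 | (R)-2-propyloxirane | CCC[C@@H]1CO1 | starting material
3 | oct-7-enylmagnesium bromide | C=CCCCCCC[Mg]Br | intermediate
4 | (R)-tridec-12-en-4-ol | CCC[C@@H](O)CCCCCCCC=C | intermediate
5 | (R)-triisopropyl(tridec-12-en-4-yloxy)silane | CCC[C@@H](O[Si](C(C)C)(C(C)C)C(C)C)CCCCCCCC=C | intermediate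
6 | but-3-en-2-one | CC(=O)C=C | starting material
7 | (R,E)-12-(triisopropylsilyloxy)pentadec-3-en-2-one | CC(=O)/C=C/CCCCCCC[C@@H](CCC)O[Si](C(C)C)(C(C)C)C(C)C | intermediate
8 | dimethyl malonate | COC(=O)CC(=O)OC | starting material
9 | dimethyl 2-[(12R)-2-oxo-12-(triisopropylsilyloxy)pentadecan-4-yl]propanedioate (Michael adduct) | CC(=O)CC(CCCCCCC[C@@H](CCC)O[Si](C(C)C)(C(C)C)C(C)C)C(C(=O)OC)C(=O)OC | intermediate
10 | methyl 6-[(R)-8-(triisopropylsilyloxy)undecyl]-2,4-dioxocyclohexane-1-carboxylate | COC(=O)C1C(=O)CC(=O)CC1CCCCCCC[C@@H](CCC)O[Si](C(C)C)(C(C)C)C(C)C | intermediate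
11 | 6-[(R)-8-(triisopropylsilyloxy)undecyl]-2,4-dioxocyclohexane-1-carboxylic acid | OC(=O)C1C(=O)CC(=O)CC1CCCCCCC[C@@H](CCC)O[Si](C(C)C)(C(C)C)C(C)C | intermediate
12 | 5-[(R)-8-(triisopropylsilyloxy)undecyl]cyclohexane-1,3-dione | O=C1CC(=O)CC(C1)CCCCCCC[C@@H](CCC)O[Si](C(C)C)(C(C)C)C(C)C | intermediate
13 | 5-[(R)-8-(triisopropylsilyloxy)undecyl]benzene-1,3-diol | Oc1cc(O)cc(c1)CCCCCCC[C@@H](CCC)O[Si](C(C)C)(C(C)C)C(C)C | intermediate
14 | 1,3-bis(benzyloxy)-5-[(R)-8-(triisopropylsilyloxy)undecyl]benzene | CCC[C@@H](O[Si](C(C)C)(C(C)C)C(C)C)CCCCCCCc1cc(OCc2ccccc2)cc(OCc2ccccc2)c1 | intermediate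
15 | (R)-11-[3,5-bis(benzyloxy)phenyl]undecan-4-ol | CCC[C@@H](O)CCCCCCCc1cc(OCc2ccccc2)cc(OCc2ccccc2)c1 | intermediate
16 | 3,5-bis(benzyloxy)benzyl bromide | BrCc1cc(OCc2ccccc2)cc(OCc2ccccc2)c1 | starting material
17 | decylmagnesium bromide | CCCCCCCCCC[Mg]Br | starting material
18 | 1,3-bis(benzyloxy)-5-undecylbenzene | CCCCCCCCCCCc1cc(OCc2ccccc2)cc(OCc2ccccc2)c1 | intermediate
19 | 2,4-bis(benzyloxy)-6-undecylbenzaldehyde | CCCCCCCCCCCc1cc(OCc2ccccc2)cc(OCc2ccccc2)c1C=O | intermediate
20 | 2,4-bis(benzyloxy)-6-undecylbenzoic acid | CCCCCCCCCCCc1cc(OCc2ccccc2)cc(OCc2ccccc2)c1C(=O)O | intermediate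
21 | 2,4-bis(benzyloxy)-6-undecylbenzoyl chloride | CCCCCCCCCCCc1cc(OCc2ccccc2)cc(OCc2ccccc2)c1C(=O)Cl | intermediate
22 | (R)-11-[3,5-bis(benzyloxy)phenyl]undecan-4-yl 2,4-bis(benzyloxy)-6-undecylbenzoate | CCCCCCCCCCCc1cc(OCc2ccccc2)cc(OCc2ccccc2)c1C(=O)O[C@H](CCC)CCCCCCCc1cc(OCc2ccccc2)cc(OCc2ccccc2)c1 | intermediate
23 | (R)-11-(3,5-dihydroxyphenyl)undecan-4-yl 2,4-dihydroxy-6-undecylbenzoate | CCCCCCCCCCCc1cc(O)cc(O)c1C(=O)O[C@H](CCC)CCCCCCCc1cc(O)cc(O)c1 | target

**Step count**
Total: 13 steps. Longest linear sequence: 10 steps (steps 1–8, 12, 13); the ring A branch (steps 9–11) joins at step 12.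

**Steps most likely to fail**

Step 6 (dehydrogenation). The hydrogen released on the catalyst may reduce part of the dione (disproportionation, or hydrogenolysis of an enol C–O bond) or the dehydrogenation may stop short of the arene. The fallback sets out from 12 and raises the oxidation level stepwise. Condensation of 12 with benzyl alcohol (PPTS cat., toluene, Dean–Stark) would give the vinylogous ester 3-(benzyloxy)-5-[(R)-8-(triisopropylsilyloxy)undecyl]cyclohex-2-en-1-one F1. Kinetic α′-deprotonation with LiN(iPr)2 in THF at −78 °C and trapping with PhSeCl would give 3-(benzyloxy)-6-(phenylselanyl)-5-[(R)-8-(triisopropylsilyloxy)undecyl]cyclohex-2-en-1-one F2. Oxidation with H2O2 and pyridine in CH2Cl2 would bring about selenoxide syn-elimination to the cross-conjugated dienone, which tautomerises to 3-(benzyloxy)-5-[(R)-8-(triisopropylsilyloxy)undecyl]phenol F3. Benzylation of the remaining phenol (BnBr, K2CO3, DMF) returns to the route at 14, bypassing 13.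

Step 12 (esterification). Acyl transfer from a doubly ortho-substituted benzoyl chloride to a secondary alcohol may be too slow, so that hydrolysis back to 20 or decomposition of 21 wins. The fallback sets out from 15 and moves the bond-forming event from the hindered acyl carbon to the carbinol carbon, with two inversions. Mitsunobu reaction of 15 with 4-nitrobenzoic acid (PPh3, DIAD, THF) would give (S)-11-[3,5-bis(benzyloxy)phenyl]undecan-4-yl 4-nitrobenzoate F4. Methanolysis (K2CO3, MeOH) would give (S)-11-[3,5-bis(benzyloxy)phenyl]undecan-4-ol F5. A second Mitsunobu reaction of F5 with acid 20 (PPh3, DIAD, toluene, 0 °C to rt), in which the carboxylate displaces the activated oxygen with inversion, returns to the route at 22 with the R configuration.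

Step 4 (key step). The conjugate addition may reverse or the enone may oligomerise under methoxide before the Claisen closure is complete. The fallback sets out from 5 and builds the same ring with the roles of the partners exchanged. Cross-metathesis of 5 with methyl acrylate (same ruthenium catalyst, CH2Cl2, 40 °C) would give methyl (R,E)-11-(triisopropylsilyloxy)tetradec-2-enoate F6. Treatment with methyl acetoacetate and NaOMe in refluxing MeOH would give, by Michael addition, dimethyl 2-acetyl-3-[(R)-8-(triisopropylsilyloxy)undecyl]pentanedioate F7 (not isolated). Dieckmann-type attack of the acetyl methyl enolate of F7 on the terminal ester closes the ring and, after acidification, returns to the route at 10.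

**Further compounds**
F1 | step 6 | 3-(benzyloxy)-5-[(R)-8-(triisopropylsilyloxy)undecyl]cyclohex-2-en-1-one | O=C1C=C(OCc2ccccc2)CC(C1)CCCCCCC[C@@H](CCC)O[Si](C(C)C)(C(C)C)C(C)C
F2 | step 6 | 3-(benzyloxy)-6-(phenylselanyl)-5-[(R)-8-(triisopropylsilyloxy)undecyl]cyclohex-2-en-1-one | O=C1C=C(OCc2ccccc2)CC(CCCCCCC[C@@H](CCC)O[Si](C(C)C)(C(C)C)C(C)C)C1[Se]c1ccccc1
F3 | step 6 | 3-(benzyloxy)-5-[(R)-8-(triisopropylsilyloxy)undecyl]phenol | Oc1cc(OCc2ccccc2)cc(c1)CCCCCCC[C@@H](CCC)O[Si](C(C)C)(C(C)C)C(C)C
F4 | step 12 | (S)-11-[3,5-bis(benzyloxy)phenyl]undecan-4-yl 4-nitrobenzoate | CCC[C@H](OC(=O)c1ccc(cc1)[N+](=O)[O-])CCCCCCCc1cc(OCc2ccccc2)cc(OCc2ccccc2)c1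
F5 | step 12 | (S)-11-[3,5-bis(benzyloxy)phenyl]undecan-4-ol | CCC[C@H](O)CCCCCCCc1cc(OCc2ccccc2)cc(OCc2ccccc2)c1
F6 | step 4 | methyl (R,E)-11-(triisopropylsilyloxy)tetradec-2-enoate | COC(=O)/C=C/CCCCCCC[C@@H](CCC)O[Si](C(C)C)(C(C)C)C(C)C
F7 | step 4 | dimethyl 2-acetyl-3-[(R)-8-(triisopropylsilyloxy)undecyl]pentanedioate | COC(=O)CC(CCCCCCC[C@@H](CCC)O[Si](C(C)C)(C(C)C)C(C)C)C(C(C)=O)C(=O)OC
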